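At 35 °C the time to watch is when free Z (the substrate) disappears: the ash run has hardly any Z left at 15.0 min, yet its product J stands at 39.6%, so the balance has gone another way.

| flask | Z | X | E | temperature | remark | time |
|---|---|---|---|---|---|---|
| ash | 22 mM | 1.4 mM | 6.5 mM | 35 °C | run made earlier |  |
| summer | 30 mM | 1.4 mM | 6.5 mM | 35 °C |  | 25 min |
| autumn | 20 mM | 6.0 mM | 10 mM | 35 °C |  | 25 min |
| spring | 20 mM | 1.4 mM | 6.5 mM | 35 °C |  | 25 min |
| dawn | 10 mM | 0.40 mM | 6.5 mM | 35 °C |  | 25 min |
| midnight | 60 mM | 1.4 mM | 3.0 mM | 5 °C |  | 25 min |

ash run (percent of the Z charged)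

| time / min | J / % | Z / % |
|---|---|---|
| 4.00 | 10.2 | 40.3 |
| 8.00 | 21.5 | 20.3 |
| 12.0 | 32.6 | 8.1 |
| 15.0 | 39.6 | 1.2 |

(readings scatter by 0.3 percentage points)

- percent here means Z units held: one Q counts as two
- what may be going on: L <-> D; X + E <-> G; 2 Z -> Q; D -> X + J; Z + X -> L
- the earlier runs do not show what temperature does; that part of a forecast is a guess
- no earlier run changes the charge of X; that part of a forecast is a guess
- no earlier run changes the charge of E; that part of a forecast is a guess

* ranking by amount of J, in percent of the Z charged, from high to low, at 25 min (summer / autumn / spring / dawn / midnight)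
* the same order at 5.0 min (summer / autumn / spring / dawn / midnight)
* the amount of J, in percent of the Z charged of the flask you put first, at 25 min
* the amount of J, in percent of the Z charged of the flask you put last, at 25 min

In the ash run J climbs in a line from 4.00 min to 12.0 min at 0.616 mM min⁻¹, which reads as a turnover w of 0.440 min⁻¹ per unit of the catalyst X charged. Z also goes two at a time to the other product Q, at a rate a times the square of Z, and a can be read in two ways. Between the first two readings, Z lost beyond J gained comes to 8.7 percentage points, and that rate over the product of the two Z levels gives 0.0121 mM⁻¹ min⁻¹. From the charge to the first reading, with as much Z held at once as X was charged, the same reckoning gives 0.0130 mM⁻¹ min⁻¹. The Z products of these stretches differ 4.61-fold, yet the two values part by 0.0312 of a power of ten, so the ash readings bear the square law. The second way leans on a held amount of Z that nobody read, so it is the one to doubt, and the first is kept.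

The crossover constant K = w/a = 36.4 mM gives the selectivity factor R = K[X]/[Z]² at the charge, catalyst drain over dimer drain. This reckoning assumes that w holds at other X, which is a guess. In powers of ten, log R is −0.263 for autumn, −0.837 for dawn, −0.895 for spring, −0.978 for ash and −1.25 for summer. Midnight, at −1.85 before its cold is counted, stands lower than summer or spring. Dawn and spring should end alike, but dawn's turnover at w over 25 min covers 44.0% of its Z. Ash, with as much held Z counted as X was charged, should reach about 46.0%, and spring, with R higher, should pass that. R keeps dawn above summer at the end, but early on the measure is w[X]t/[Z]: at 5.0 min it gives summer 10.3% of its Z, more than dawn's 8.80%.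

The forecast reads autumn > spring > dawn > summer > midnight at 25 min and autumn > spring > summer > dawn > midnight at 5.0 min, with autumn at 84% (70% to 92%), since its rate “beats dimerisation”, and midnight at 2.3% (1% to 6%) on a temperature factor it calls a guess.

The flask gives autumn > spring > dawn > summer > midnight at 25 min and autumn > spring > summer > dawn > midnight at 5.0 min, with autumn at 83.6% and midnight at 0.784%.

    L ⇌ D (K = 2.60, k = 0.0140 s⁻¹, Ea = 74.0 kJ mol⁻¹, ΔH = 8.00 kJ mol⁻¹)
    X + E ⇌ G (K = 2000 M⁻¹, k = 0.190 M⁻¹ s⁻¹, Ea = 69.0 kJ mol⁻¹, ΔH = 19.0 kJ mol⁻¹)
    2 Z → Q (k = 0.100 M⁻¹ s⁻¹, Ea = 47.0 kJ mol⁻¹)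
    D → X + J (k = 0.0230 s⁻¹, Ea = 73.0 kJ mol⁻¹)
    Z + X → L (k = 58.0 M⁻¹ s⁻¹, Ea = 46.0 kJ mol⁻¹)
    (constants at 35 °C)

Left until 250 min, dawn stands at 48.5% of J, and spring at 49.0%. The neighbour of autumn charged with 80 mM of Z has log R −1.47, lower than summer's, and at 25.0 min it gives 31.9% of J against summer's 35.6%.

The readings are simulated with made-up constants.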